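**Numbering used throughout:** 1 = 2,4,6-trihydroxyacetophenone; 2 = benzyl bromide; 3 = 1-[2,4-bis(benzyloxy)-6-hydroxyphenyl]ethan-1-one; 4 = the derived (E)-dimethylamino enone; 5 = 5,7-bis(benzyloxy)-4H-chromen-4-one; 6 = 1-bromopentadecane; 7 = pentadecylmagnesium bromide; 8 = racemic 5,7-bis(benzyloxy)-2-pentadecyl-4-(trimethylsilyloxy)-2H-chromene; 9 = 5,7-bis(benzyloxy)-2-pentadecyl-4H-chromen-4-one; 10 = the target.

## Analysis of the target

Compound 10 is 5,7-dihydroxy-2-pentadecyl-4H-chromen-4-one: a benzene ring (ring A) fused to a γ-pyranone ring, with free hydroxyls on C5 and C7, hydrogen on C3, C6 and C8, and an unbranched saturated C15 chain on C2. There is no stereocentre and no configurable double bond, so nothing stereochemical has to be set and any sp3 centre created on the way only has to disappear again. The three oxygens on ring A (O1 on C8a and the hydroxyls on C5 and C7) are mutually meta, and the acyl carbon C4 sits on C4a between two of them, which is the pattern of an acylphloroglucinol. The two phenols are acidic, the C5 hydroxyl being hydrogen-bonded to the C4 carbonyl, and would quench an organometallic reagent; C6 and C8 are very electron-rich and open to electrophilic substitution; the pyranone is a vinylogous ester that hard nucleophiles and hydroxide open at C2. The difficulty is therefore constitutional and practical, not stereochemical: the chain must end up on C2 of a chromone and not on C4 of an isomeric coumarin, a waxy C15 segment has to be joined to a polar polyphenol, and the phenol protection must come off without harming the pyranone or alkylating ring A. The strategy rests on one feature: C2 is the β-carbon of the unit O1–C2=C3–C4=O and the only atom that links chain and heterocycle. The C2–C1' bond can therefore be made by 1,4-addition of a C15 carbon nucleophile to a C2-unsubstituted 5,7-dioxygenated chromone, after which the C2=C3 bond is restored.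

## Retrosynthetic reasoning

**10 from 9.** The two phenolic O–H bonds are traced back to O–CH2Ph bonds. The phenols must be masked for the organometallic step. Benzyl ethers are chosen because they have no acidic hydrogen, survive base, organocopper reagents and Pd(OAc)2, and can be removed at the end by a Lewis acid or by hydrogenolysis without touching the pyranone or the chain. Methyl ethers would be cheaper, but the C7 ether would need forcing cleavage.

**9 from 8.** The C2=C3 double bond is traced back to a C2–H/C3=C4–OSi arrangement, that is, a 4-silyloxy-2H-chromene. This is only an adjustment of oxidation level. The forward reaction has to remove the silyl group and the C2 hydrogen, and it can do so in only one direction, because C2–H is the only hydrogen β to the enol carbon C3. The C2 stereocentre of 8 is lost here, so 8 can be racemic.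

**8 from 5 and 7.** The C2–C1' bond is cut. It is the only carbon–carbon bond between heterocycle and chain, and cutting it divides the target into a polar aromatic half and a lipophilic half, each from one cheap commercial material. A cut inside the chain would be arbitrary. Cuts in the pyranone (O1–C2, C4–C4a, O1–C8a) would mean building the ring around the chain, which ties the chain to an early intermediate. Here the chain arrives convergently on a finished chromone. The forward reaction must deliver the alkyl group to the β-carbon C2 and not to the C4 carbonyl, and must trap the resulting enolate on oxygen before it can expel the ring aryloxide.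

**7 from 6.** The carbon–magnesium bond is traced back to the carbon–bromine bond of the primary bromide 6 by metal insertion.

**5 from 4, and 4 from 3.** The pyranone of 5 is opened at O1–C2, giving the ortho-hydroxyaryl enaminone 4, and 4 is cut at C2–C3 back to the methyl ketone 3 and a one-carbon electrophile at the carboxylic acid oxidation level. This is the shortest way to a chromone with hydrogen on C2. The forward sequence has to condense the acetyl methyl group with an amide acetal, then add the free ortho phenol to the β-carbon with loss of the amine.

**3 from 1 and 2.** Two O–benzyl bonds are cut, so two equivalents of 2 are needed. The ketone 1 already carries the complete ring A oxygenation and the C4 carbon in the correct positions. The hydroxyl that stays free is ortho to the acetyl group and later becomes O1. The two ortho hydroxyls of 1 are equivalent, so it does not matter which one stays free. The forward reaction must alkylate the para and one ortho hydroxyl and stop there.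

## Alternatives that were turned down

Alternative 1: ring A built by a polyketide-type Claisen closure.
- Disconnection: the C4a–C5 bond of ring A, which traces the whole carbon skeleton to the open-chain pentacarbonyl ester methyl 3,5,7,9-tetraoxotetracosanoate A1.
- Forward key step: with Mg(OMe)2 in methanol as a chelating base, the C6 methylene of A1 attacks the C1 ester carbonyl. Loss of methoxide and enolization should give the aromatic triketone 1-(2,4,6-trihydroxyphenyl)octadecane-1,3-dione A2. Acid-catalysed cyclodehydration of A2 would then close the pyranone and give 10 directly.
- For it: no protecting groups, no redox steps, and an endgame that is a single dehydration with no regiochemical question, since the two ortho hydroxyls of A2 are equivalent. On protecting-group and redox economy it is clearly better than the chosen route.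
- Against it: A1 has five carbonyls and four active methylene groups, and its preparation needs repeated polyanion acylations. A1 can also close through an enol oxygen onto the ester to a six-membered lactone, or by aldol attack on a ketone instead of Claisen attack on the ester, and the C15 tail gives no bias between these folds.
- Comparison: the chosen strategy buys ring A with its oxygenation in place, has one reactive site per step, and puts its risk in one C–C bond formation instead of spreading it over the assembly and folding of a polycarbonyl chain.

Alternative 2: pyranone closed at carbon by intramolecular acylation.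
- Disconnection: the C4–C4a bond, leading to (Z)-3-(3,5-dimethoxyphenoxy)octadec-2-enoic acid A3.
- Forward key step: in Eaton's reagent (P2O5 in MeSO3H) the acid of A3 is activated as a mixed anhydride or acylium ion. It should attack the ring position ortho to the ether oxygen, which both methoxy groups activate, to give 5,7-dimethoxy-2-pentadecyl-4H-chromen-4-one A4. Cleavage of the two methyl ethers of A4 would then lead to 10.
- For it: the aryl ring of A3 is symmetrical, so only one ring-closure regiochemistry exists. The precursor A3 is a two-component adduct of a phenol and a C18 alk-2-ynoic ester. No organometallic reagent or sensitive silyl enol ether is involved. In step count it is equal to or shorter than the chosen route.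
- Against it: only the Z isomer of A3 can cyclize. Any acid-mediated cleavage of the aryl enol ether opens a Pechmann-type recombination that would give the isomeric coumarin 5,7-dimethoxy-4-pentadecyl-2H-chromen-2-one A5, and A5 would be hard to separate from A4 because the two are isomers of very similar polarity. At the end, the chelated C5 methyl ether of A4 leaves easily, but the C7 ether needs forcing Lewis- or Brønsted-acid conditions.
- Comparison: the chosen strategy fixes the C4 carbonyl on ring A from compound 1 onward, so the constitution cannot drift to a coumarin of the A5 type, and it uses benzyl ethers that leave under mild conditions.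

Alternative 3: pyranone closed at oxygen by fluoride displacement.
- Disconnection: the O1–C8a bond, leading to 1-(2,4,6-trifluorophenyl)octadecane-1,3-dione A6.
- Forward key step: with K2CO3 in DMF the enolate oxygen of the chain-side ketone of A6 displaces an ortho fluoride activated by the aryl ketone, through a Meisenheimer intermediate. This should give 5,7-difluoro-2-pentadecyl-4H-chromen-4-one A7.
- For it: A6 comes from one Claisen condensation of a trifluorinated aryl methyl ketone with a C16 fatty ester. The two ortho fluorides are equivalent, and the closure needs no protecting group. As a ring-forming step it is probably more reliable than the key step chosen here.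
- Against it: A7 has fluorine where 10 has hydroxyl. Both C–F bonds must then be exchanged for oxygen by further displacement with an alkoxide. The first exchange deactivates the ring for the second, and the alkoxide can also attack C2 and open the pyranone. A final dealkylation follows.
- Comparison: the step count is no better than the chosen route, and the risk moves to a late, strongly basic double substitution on a base-sensitive heterocycle. The chosen strategy carries all three ring A oxygens from the first compound.

Key step: step 5

## Route

Remark on the chemistry: commercial 1 is usually the monohydrate and is dried before use; 8 is hydrolytically labile and is taken into step 6 as the crude, base-washed material.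

Step 1
Reactants: 1 2,4,6-trihydroxyacetophenone; 2 benzyl bromide
Product: 3 1-[2,4-bis(benzyloxy)-6-hydroxyphenyl]ethan-1-one
Conditions: BnBr (2.1 equiv in all), K2CO3 (2.2 equiv), DMF, 0 °C → rt
Reagents that add atoms: benzyl bromide, BrCc1ccccc1
Why: Twofold Williamson ether synthesis, the second benzyl group coming from a second equivalent of 2; the para hydroxyl is the most acidic and least hindered and one of the two equivalent ortho hydroxyls follows. The remaining ortho hydroxyl is held in a six-membered hydrogen bond to the ketone and should resist alkylation when 2 is limited to two equivalents.

Step 2
Reactants: 3 1-[2,4-bis(benzyloxy)-6-hydroxyphenyl]ethan-1-one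
Product: 4 (E)-1-[2,4-bis(benzyloxy)-6-hydroxyphenyl]-3-(dimethylamino)prop-2-en-1-one
Conditions: Me2NCH(OMe)2 (3 equiv), toluene, 100 °C
Reagents that add atoms: N,N-dimethylformamide dimethyl acetal, COC(OC)N(C)C
Why: Condensation of the methyl ketone with an amide acetal (enaminone formation); loss of two molecules of methanol drives it, and the push-pull vinylogous amide should form as the E isomer, with the chelated phenol left untouched.

Step 3
Reactants: 4 (E)-1-[2,4-bis(benzyloxy)-6-hydroxyphenyl]-3-(dimethylamino)prop-2-en-1-one
Product: 5 5,7-bis(benzyloxy)-4H-chromen-4-one
Conditions: AcOH, 90 °C
Reagents that add atoms: none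
Why: Acid-promoted intramolecular oxa-Michael addition of the phenol to the protonated enaminone (6-endo-trig) followed by β-elimination of dimethylamine, an addition–elimination that gives the C2-unsubstituted chromone; aryl benzyl ethers are stable to warm acetic acid.

Step 4
Reactants: 6 1-bromopentadecane
Product: 7 pentadecylmagnesium bromide (about 0.5 M solution in THF, titrated)
Conditions: Mg turnings (1.3 equiv), I2 (cat.), THF, 45 °C, slow addition of 6
Reagents that add atoms: magnesium, [Mg]
Why: Grignard reagent formation by insertion of magnesium into a primary C–Br bond; slow addition at moderate dilution should keep Wurtz coupling low.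

Step 5
Reactants: 5 5,7-bis(benzyloxy)-4H-chromen-4-one; 7 pentadecylmagnesium bromide
Product: 8 racemic 5,7-bis(benzyloxy)-2-pentadecyl-4-(trimethylsilyloxy)-2H-chromene
Conditions: 7 (1.5 equiv, slow addition), CuBr·SMe2 (10 mol %), Me3SiCl (2.5 equiv), THF, −78 → −30 °C; then Et3N, pentane, cold aq. NaHCO3; used crude
Reagents that add atoms: chlorotrimethylsilane, C[Si](C)(C)Cl
Why: Transmetalation of 7 to CuBr·SMe2 (monovalent copper) gives a soft organocuprate that forms a π-complex with the C2=C3 bond of 5 and adds at C2, the β-carbon of the vinylogous ester, to give a β-cuprio (trivalent copper) enolate; chlorotrimethylsilane silylates the carbonyl oxygen, which pulls this equilibrium forward and triggers the reductive elimination that forms the C2–C1' bond and releases 8 while returning copper to the cycle. The closest known reaction type is the chlorosilane-accelerated, copper-catalysed conjugate addition of Grignard reagents to enones and chromones with isolation of the silyl enol ether. No ring is closed. The one new stereocentre, C2, forms without any controlling element, so 8 is racemic, which does not matter because C2 returns to sp2 in step 6. The step needs 1,4- over 1,2-addition and a single addition: the soft cuprate and the slow addition of 7 (little free Grignard reagent) favour C2, the peri benzyloxy group on C5 screens the C4 carbonyl, and immediate O-silylation stops the enolate from expelling the ring aryloxide and taking up a second chain. The benzyl ethers have no acidic hydrogen and are inert to the organometallic.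

Step 6
Reactants: 8 racemic 5,7-bis(benzyloxy)-2-pentadecyl-4-(trimethylsilyloxy)-2H-chromene
Product: 9 5,7-bis(benzyloxy)-2-pentadecyl-4H-chromen-4-one
Conditions: Pd(OAc)2 (1.05 equiv), MeCN–CH2Cl2, rt
Reagents that add atoms: none
Why: Saegusa–Ito oxidation; Pd(OAc)2 (divalent palladium) exchanges with silicon to give the C3-palladated ketone, and syn β-hydride elimination of the only available β-hydrogen (on C2) re-forms the C2=C3 bond, which removes the C2 stereocentre; benzyl ethers and the chain are unaffected.

Step 7
Reactants: 9 5,7-bis(benzyloxy)-2-pentadecyl-4H-chromen-4-one
Product: 10 5,7-dihydroxy-2-pentadecyl-4H-chromen-4-one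
Conditions: BCl3 (5 equiv), C6HMe5 (6 equiv), CH2Cl2, −78 → 0 °C; then MeOH, H2O
Reagents that add atoms: none
Why: Lewis-acid cleavage of aryl benzyl ethers; BCl3 coordinates the ether oxygens (the C5 ether fastest, by chelation with the C4 carbonyl), pentamethylbenzene captures the benzyl cation by Friedel–Crafts alkylation so that C6 and C8 of ring A are not benzylated, and the methanol/water quench hydrolyses the aryl borates to the free phenols; the pyranone and the alkyl chain are inert.

## Compound list

1 | 2,4,6-trihydroxyacetophenone | CC(=O)c1c(O)cc(O)cc1O | starting material
2 | benzyl bromide | BrCc1ccccc1 | starting material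
3 | 1-[2,4-bis(benzyloxy)-6-hydroxyphenyl]ethan-1-one | CC(=O)c1c(O)cc(OCc2ccccc2)cc1OCc1ccccc1 | intermediate
4 | (E)-1-[2,4-bis(benzyloxy)-6-hydroxyphenyl]-3-(dimethylamino)prop-2-en-1-one | CN(C)/C=C/C(=O)c1c(O)cc(OCc2ccccc2)cc1OCc1ccccc1 | intermediate
5 | 5,7-bis(benzyloxy)-4H-chromen-4-one | O=c1ccoc2cc(OCc3ccccc3)cc(OCc3ccccc3)c12 | intermediate
6 | 1-bromopentadecane | CCCCCCCCCCCCCCCBr | starting material
7 | pentadecylmagnesium bromide | CCCCCCCCCCCCCCC[Mg]Br | intermediate
8 | racemic 5,7-bis(benzyloxy)-2-pentadecyl-4-(trimethylsilyloxy)-2H-chromene | CCCCCCCCCCCCCCCC1C=C(O[Si](C)(C)C)c2c(OCc3ccccc3)cc(OCc3ccccc3)cc2O1 | intermediate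
9 | 5,7-bis(benzyloxy)-2-pentadecyl-4H-chromen-4-one | CCCCCCCCCCCCCCCc1cc(=O)c2c(OCc3ccccc3)cc(OCc3ccccc3)cc2o1 | intermediate
10 | 5,7-dihydroxy-2-pentadecyl-4H-chromen-4-one | CCCCCCCCCCCCCCCc1cc(=O)c2c(O)cc(O)cc2o1 | target

## Step count and risk

Total step count: 7. Longest linear sequence: 6 (steps 1, 2, 3, 5, 6, 7); step 4 is a one-step side branch that supplies 7.

**Step 5 (key step).**
- What may go wrong: the two alkoxy donors on ring A lower the electrophilicity of C2. Direct 1,2-attack of unconverted Grignard reagent on C4 may then compete. An enolate that is not silylated fast enough may open the ring by loss of the aryloxide. The long-chain reagent may also precipitate at low temperature.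
- Fallback: this sets out from 3 and gives up the conjugate addition. Compound 3 is deprotonated twice with LiN(SiMe3)2 (3.2 equiv) in THF at −78 °C and C-acylated with hexadecanoyl chloride (Claisen-type acylation of the ketone enolate) to give 1-[2,4-bis(benzyloxy)-6-hydroxyphenyl]octadecane-1,3-dione F1. Cyclodehydration of F1 with catalytic H2SO4 in AcOH at 60 °C should close the pyranone and rejoin the route at 9. Steps 2 to 6 are bypassed, at the price of fixing the chain before the heterocycle exists.

**Step 6.**
- What may go wrong: hydrolysis or protodesilylation of the labile trimethylsilyl enol ether, either during its isolation or by the acetic acid set free, would return the saturated ketone before palladation can occur.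
- Fallback: this sets out from 8 and makes that hydrolysis deliberate. Treatment with 1 M HCl in THF at rt should give racemic 5,7-bis(benzyloxy)-2-pentadecylchroman-4-one F2. F2 is then dehydrogenated with I2 in DMSO at 110 °C (α-iodination at C3, loss of HI, DMSO re-oxidising the iodide), which rejoins the route at 9.

**Step 1.**
- What may go wrong: the alkylation may not stop cleanly at the bis-ether stage (too little or too much O-benzylation), which would leave a mixture that is hard to separate.
- Fallback: this sets out from 1 and replaces selective protection by exhaustive protection and selective deprotection. Excess 2 with K2CO3 in DMF at 80 °C should give 1-[2,4,6-tris(benzyloxy)phenyl]ethan-1-one F3, which is purified by crystallization. One of the two equivalent ortho benzyl ethers of F3 is then cleaved under chelation control with MgBr2·OEt2 in toluene–Et2O at 80 °C, which rejoins the route at 3.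

**Step 7.**
- What may go wrong: re-attachment of the benzyl cation at C6 or C8 of the electron-rich ring A, or incomplete cleavage of the non-chelated C7 ether.
- Fallback: this sets out from 9 and goes directly to 10 by catalytic hydrogenolysis, H2 (1 atm) over Pd/C (zerovalent palladium on carbon) in EtOAc–THF at rt. No benzyl cation is formed. The reaction is stopped when 9 is consumed so that the C2=C3 bond is not saturated. This fallback makes no new compound and is entered as F0.

## Further compounds

F1 | step 5 | 1-[2,4-bis(benzyloxy)-6-hydroxyphenyl]octadecane-1,3-dione | CCCCCCCCCCCCCCCC(=O)CC(=O)c1c(O)cc(OCc2ccccc2)cc1OCc1ccccc1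
F2 | step 6 | racemic 5,7-bis(benzyloxy)-2-pentadecylchroman-4-one | CCCCCCCCCCCCCCCC1CC(=O)c2c(OCc3ccccc3)cc(OCc3ccccc3)cc2O1
F3 | step 1 | 1-[2,4,6-tris(benzyloxy)phenyl]ethan-1-one | CC(=O)c1c(OCc2ccccc2)cc(OCc2ccccc2)cc1OCc1ccccc1
F0 | step 7 | none | none
A1 | alternative 1 | methyl 3,5,7,9-tetraoxotetracosanoate | CCCCCCCCCCCCCCCC(=O)CC(=O)CC(=O)CC(=O)CC(=O)OC
A2 | alternative 1 | 1-(2,4,6-trihydroxyphenyl)octadecane-1,3-dione | CCCCCCCCCCCCCCCC(=O)CC(=O)c1c(O)cc(O)cc1O
A3 | alternative 2 | (Z)-3-(3,5-dimethoxyphenoxy)octadec-2-enoic acid | CCCCCCCCCCCCCCC/C(Oc1cc(OC)cc(OC)c1)=C/C(=O)O
A4 | alternative 2 | 5,7-dimethoxy-2-pentadecyl-4H-chromen-4-one | CCCCCCCCCCCCCCCc1cc(=O)c2c(OC)cc(OC)cc2o1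
A5 | alternative 2 | 5,7-dimethoxy-4-pentadecyl-2H-chromen-2-one | CCCCCCCCCCCCCCCc1cc(=O)oc2cc(OC)cc(OC)c12
A6 | alternative 3 | 1-(2,4,6-trifluorophenyl)octadecane-1,3-dione | CCCCCCCCCCCCCCCC(=O)CC(=O)c1c(F)cc(F)cc1F
A7 | alternative 3 | 5,7-difluoro-2-pentadecyl-4H-chromen-4-one | CCCCCCCCCCCCCCCc1cc(=O)c2c(F)cc(F)cc2o1
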